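**Target:** 3-(4-hydroxyphenyl)-5-methoxy-4,7-diphenyl-1-benzofuran-2,6-dione (5-O-methylxylerythrin), C27H18O5.

Assumption: the target has no stereocentre and no stereogenic double bond, so no asymmetric step is needed; reagents that donate heavy atoms are numbered as compounds.

**Retrosynthetic overview**
1. Target 9 ⇐ xylerythrin 7 by selective O-methylation of the 5-OH, a doubly vinylogous acid.
2. 7 ⇐ leuco lactone 6 by dehydrogenation; 6 ⇐ C3–C3a disconnection into triol 5 (nucleophilic ring C–H) and the α-cation of 4-hydroxyphenylacetic acid. The α-carbon, normally an enolate nucleophile, is used with inverted polarity and delivered by 4-hydroxymandelic acid 4.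
3. 5 ⇐ triacetate 3 ⇐ 2,5-diphenyl-1,4-benzoquinone 1 (Thiele–Winter acetoxylation).
4. Ring order: the central carbocycle with both phenyls is bought; the five-membered lactone is the only ring formed (step 2), then the quinone methide is generated by oxidation.

**Route**

Step 1
Reactants: 1 2,5-diphenyl-1,4-benzoquinone; 2 acetic anhydride
Product: 3 3,6-diphenylbenzene-1,2,4-triyl triacetate
Conditions: Ac2O (solvent), BF3·OEt2 (0.3 equiv), 45 °C, 24 h
Reagents that add atoms: acetic anhydride (2), CC(=O)OC(C)=O
Why: Thiele–Winter acetoxylation: the Lewis-acid-activated quinone takes up acetate by 1,4-addition at one of its two equivalent unsubstituted ring carbons and the resulting hydroquinone is acetylated, which installs the future C6 oxygen and leaves a single ring C–H.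

Step 2
Reactants: 3 3,6-diphenylbenzene-1,2,4-triyl triacetate; 4 (RS)-4-hydroxymandelic acid
Product: 7 xylerythrin [5-hydroxy-3-(4-hydroxyphenyl)-4,7-diphenyl-1-benzofuran-2,6-dione], via triol 5 (not isolated), via leuco lactone 6 (not isolated)
Conditions: AcOH/6 M HCl (3:1), Ar, 95 °C, 3 h; then 4 (1.2 equiv, added over 2 h), 80 °C, 8 h; then FeCl3 (2.2 equiv), 20 °C, 0.5 h
Reagents that add atoms: none
Why: Acid unmasks triol 5 and ionises 4 to its O-protonated para-quinone methide, an α-cation (enolonium) equivalent of 4-hydroxyphenylacetic acid, which alkylates the only free ring carbon of 5 (ortho and para to OH groups) in a Friedel–Crafts alkylation; the ortho OH then closes the lactone and FeCl3 dehydrogenates catechol 6 to the quinone methide, erasing the racemic C3 centre of 6 so that no stereocentre remains.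

Step 3
Reactants: 7 xylerythrin; 8 (trimethylsilyl)diazomethane
Product: 9 3-(4-hydroxyphenyl)-5-methoxy-4,7-diphenyl-1-benzofuran-2,6-dione (target)
Conditions: TMSCHN2 (1.0 equiv, 2 M in hexanes), toluene/MeOH (4:1), −20 to 0 °C
Reagents that add atoms: (trimethylsilyl)diazomethane (8), C[Si](C)(C)C=[N+]=[N-]
Why: Diazoalkane O-methylation follows acidity, and the 5-OH (conjugated through C4, C3a and C3 to the lactone carbonyl, as in 4-hydroxycoumarin) is expected to be clearly more acidic than the 4'-phenol, so one equivalent should methylate it alone; the fully substituted ring alkenes resist dipolar cycloaddition.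

**Compound list**
1 | 2,5-diphenyl-1,4-benzoquinone | O=C1C=C(c2ccccc2)C(=O)C=C1c1ccccc1 | starting material
2 | acetic anhydride | CC(=O)OC(C)=O | starting material
3 | 3,6-diphenylbenzene-1,2,4-triyl triacetate | CC(=O)Oc1cc(-c2ccccc2)c(OC(C)=O)c(OC(C)=O)c1-c1ccccc1 | intermediate
4 | (RS)-4-hydroxymandelic acid (racemic) | OC(C(=O)O)c1ccc(O)cc1 | starting material
5 | 3,6-diphenylbenzene-1,2,4-triol | Oc1cc(-c2ccccc2)c(O)c(O)c1-c1ccccc1 | intermediate (not isolated)
6 | 5,6-dihydroxy-3-(4-hydroxyphenyl)-4,7-diphenyl-1-benzofuran-2(3H)-one (racemic at C3) | O=C1Oc2c(-c3ccccc3)c(O)c(O)c(-c3ccccc3)c2C1c1ccc(O)cc1 | intermediate (not isolated)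
7 | xylerythrin, 5-hydroxy-3-(4-hydroxyphenyl)-4,7-diphenyl-1-benzofuran-2,6-dione | OC1=C(c2ccccc2)C2=C(c3ccc(O)cc3)C(=O)OC2=C(c2ccccc2)C1=O | intermediate
8 | (trimethylsilyl)diazomethane | C[Si](C)(C)C=[N+]=[N-] | starting material
9 | 3-(4-hydroxyphenyl)-5-methoxy-4,7-diphenyl-1-benzofuran-2,6-dione | COC1=C(c2ccccc2)C2=C(c3ccc(O)cc3)C(=O)OC2=C(c2ccccc2)C1=O | target

**Totals**
Total step count: 3. Longest linear sequence: 3 steps (1 → 3 → 7 → 9).

**Steps most likely to fail, with fallbacks**

Step 2 is the most exposed. The ring carbon is flanked by a phenyl and an OH, the electrophile can self-condense, and the electron-rich triol could simply reduce the quinone methide. The fallback sets out from triol 5 (made from 3 as in the first stage of step 2) and comes back at leuco lactone 6. Triol 5 is condensed with the small electrophile glyoxylic acid monohydrate (AcOH/aq. HCl, 50 °C; hydroxyalkylation then lactonisation) to give racemic 3,5,6-trihydroxy-4,7-diphenyl-1-benzofuran-2(3H)-one F3. F3 is heated in molten phenol (20 equiv) with MeSO3H; its C3–OH ionises to the lactone α-cation, stabilised as a quinone methide by the para 6-OH, and this arylates phenol at its para carbon to give 6. FeCl3 then oxidises 6 to 7 as before. The inverted-polarity bond formation moves from C3–C3a to C3–aryl.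

Step 3 may give some 4'-O-methyl or dimethyl ether if the acidity gap is smaller than estimated. The fallback sets out from 7 and comes back at 9. It replaces O-alkylation by acid-catalysed addition–elimination: MeOH, HC(OMe)3, H2SO4 (cat.), reflux. The C5 carbon is a vinylogous acyl carbon and exchanges OH for OMe as lawsone and 4-hydroxycoumarin do, a pathway a true phenol cannot follow. No compound outside the list is made (entry F0).

Step 1 may be sluggish because both quinone double bonds carry a phenyl. The fallback sets out from 1 and comes back at 5. Nucleophilic (Weitz–Scheffer) epoxidation with t-BuOOH/DBU in CH2Cl2 gives racemic 2,3-epoxy-2,5-diphenyl-2,3-dihydro-1,4-benzoquinone F1. Conc. H2SO4 isomerises it to 2-hydroxy-3,6-diphenyl-1,4-benzoquinone F2. Na2S2O4 (EtOAc/H2O) reduces F2 to triol 5, which enters step 2 at its second stage.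

**Further compounds**
F1 | step 1 | 2,3-epoxy-2,5-diphenyl-2,3-dihydro-1,4-benzoquinone (racemic, cis-fused epoxide) | O=C1C(c2ccccc2)=CC(=O)C2(c3ccccc3)OC12
F2 | step 1 | 2-hydroxy-3,6-diphenyl-1,4-benzoquinone | O=C1C(O)=C(c2ccccc2)C(=O)C=C1c1ccccc1
F3 | step 2 | 3,5,6-trihydroxy-4,7-diphenyl-1-benzofuran-2(3H)-one (racemic) | O=C1Oc2c(-c3ccccc3)c(O)c(O)c(-c3ccccc3)c2C1O
F0 | step 3 | none | none
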